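The larch run was what I had, so I asked it one thing: at a given moment, how fast was E made against how fast it was used? A Z holds two Q units, so I read Z as E meeting Q. Half of each gain in Z is then E used, and the gain in E plus that is E made.

common to all: Q 2.2 M
- larch: X 5 mol%; run made earlier
- flask: X 10 mol%; time 5.0 d
larch run (percent of the Q charged)

| time / d | E / % | Z / % | Q / % |
|---|---|---|---|
| 0.417 | 12 | 2 | 87 |
| 1.25 | 52 | 12 | 43 |
| 2.50 | 67 | 21 | 10 |
| 4.00 | 74 | 27 | 3 |
| 5.00 | 75 | 21 | 2 |

(each reading ± 2 percentage points)
- percent here means Q units held: one Z counts as two
- the earlier runs were read with a standard deviation of 2 percentage points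
- no earlier run changes the charge of X; that part of a forecast is a guess
- the species in which most of what was charged as Q, at 5.0 d sits (Q / E / Z)
- the largest share itself, whichever of these holds it, in percent of the Q charged

In larch, made over used was 9.00 between 0.417 d and 1.25 d, then 4.33 up to 2.50 d, so it drifted down as E rose. If both rates carry [Q], it cancels and the ratio goes as one over E. Multiplying each ratio by the mean E gave 288% and 258%. I took their mean, 273%, as C, the share of E at which making and use balance, a selectivity factor.

Each E used puts two units into Z, so Z grows roughly as E times E over C. With E and Z filling the charge, larch came to 77.8%, higher than the reading of 75%.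

I turned time first: larch held 2% Q at 5.00 d, so longer had little to add. The Q charge stayed put. That left X: if C followed the loading, it became 546% and E 86.3%.

The forecast said E at 74%, within 66% to 80%, noting that “X order in each path is unknown”; my own reckoning of E stood higher.

The flask gave E at 80.9%, with Z at 19.1% and Q at 0.0364%.

    Q + E → Z (k = 1.70 × 10⁻⁶ M⁻¹ s⁻¹)
    2 X → J (k = 4.10 × 10⁻⁵ M⁻¹ s⁻¹)
    Q + X → D + E (k = 4.20 × 10⁻⁶ M⁻¹ s⁻¹)
    Q + D → E + D, rate k4*[D]*[Q] (k = 2.30 × 10⁻⁴ M⁻¹ s⁻¹)

Between 0.500 d and 2.50 d the flask's C was 411%, more than in larch but less than proportion gave. E stopped short of the charge because of the loss of Q + E to Z: without that step this flask ends at 99.9%, not 80.9%.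

For a neighbouring flask, the same as this one but with 4 mol% of X, the power of the loading that took C from larch to this flask gives C of 239% and E of 75.9%; that neighbour computes to 72.5%.

Readings and results stem from a simulated flask from invented constants; noise was put on by code.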